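(The runs stem from a simulated flask for an exercise; the scatter is artificial.)

**Your question.** You want a quick number, and you suspect reagent will hold these flasks back, as it seemed to on Sunday.

the same everywhere: free catalyst 0.24 mM; second catalyst 0.55 mM
- Sunday's: substrate 0.050 M; reagent 0.030 M; temperature 65 °C; run made earlier
- Thursday's: substrate 0.050 M; reagent 0.12 M; temperature 76 °C; run made earlier
- Wednesday's: substrate 0.025 M; reagent 0.060 M; temperature 65 °C; run made earlier
- ochre: substrate 0.050 M; reagent 0.0600 M; at 80 °C until 10 h, from then on at 60 °C; time 20 h
- violet: substrate 0.050 M; reagent 0.0600 M; temperature 80 °C; time 20 h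
- green: substrate 0.050 M; reagent 0.0600 M; temperature 60 °C; time 20 h

- Sunday's (time / h: open intermediate / %, target / %): 4.00: 77, 8; 8.00: 69, 20; 12.0: 59, 31; 25.0: 38, 53; 48.0: 32, 60
- Thursday's (time / h: open intermediate / %, target / %): 2.00: 78, 11; 6.00: 57, 35; 12.0: 35, 57; 15.0: 24, 64; 25.0: 10, 77
- Wednesday's (time / h: open intermediate / %, target / %): 10.0: 62, 29; 20.0: 38, 54; 30.0: 23, 68; 40.0: 16, 78; 48.0: 9, 84

(readings scatter by 1.5 percentage points)

- percentages count the substrate that a species holds: one idle adduct counts as two
- target is meant together with its idle adduct
- what may be going on: substrate + free catalyst -> free catalyst + open intermediate; second catalyst + open intermediate <-> catalyst intermediate; reagent + catalyst intermediate -> second catalyst + target; open intermediate -> side product; substrate + target <-> idle adduct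
- in an amount of target, one idle adduct counts as one target

1. the flask that comes out highest in amount of open intermediate, in percent of the substrate charged, or "all alike" when all lie within 1.5 percentage points (ochre / violet / green / all alike)
2. open intermediate at the end, in percent of the substrate charged, ochre
3. open intermediate at the end, in percent of the substrate charged, violet
4. open intermediate at the end, in percent of the substrate charged, green

**Slow decay.** Open intermediate leaves slowly. In Wednesday's run it falls from 38% to 16% between 20.0 h and 40.0 h, a pseudo-first-order constant of 0.0432 /h at 65 °C. Thursday's run, from 57% to 10%, reads 0.0916 /h at 76 °C. These runs differ in their charges as well as their temperatures, but if I put the whole difference down to temperature, they give an apparent activation energy of 67.0 kJ/mol. So I take 0.0302 /h at 60 °C and 0.119 /h at 80 °C.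

**Clearance dose.** For ochre, 1.49 is the clearance dose: constant times hours, summed over a flask's temperature stages. Running Wednesday's and Thursday's lines back to the start and averaging gives 94.5%. My first answers are therefore ochre 21.3%, violet 8.75% and green 51.6%.

**Second round.** Now put violet's answer back. Count the rest of its charge as target, and reagent left is 0.0144 M. That is more than the 0.00350 M Sunday's run held at 25.0 h. Sunday's open intermediate was still falling up to that reading, from 59% at 12.0 h to 38%, so I keep my numbers.

**The forecast.** It names green highest, with ochre 23.5% (18% to 29%), violet 13% (8% to 19%) and green 45% (39% to 52%). On reagent it says: “The rate is therefore near zero order in reagent”. My green stands higher than its green, and my violet lower than its violet.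

**The flasks.** Green ends at 49.1%, ochre at 23.1% and violet at 10.4%, so green comes out highest.

    substrate + free catalyst → free catalyst + open intermediate (k = 117 /M/min, Ea = 66.0 kJ/mol)
    second catalyst + open intermediate ⇌ catalyst intermediate (K = 130 /M, k = 3.29 /M/min, Ea = 53.0 kJ/mol, ΔH = −50.0 kJ/mol)
    reagent + catalyst intermediate → second catalyst + target (k = 44.9 /M/min, Ea = 68.0 kJ/mol)
    open intermediate → side product (k = 2.76 × 10⁻⁴ /min, Ea = 118 kJ/mol)
    substrate + target ⇌ idle adduct, settled at all times (K = 431 /M, ΔH = −58.0 kJ/mol)
    (constants at 80 °C)

**Neighbour.** Take a flask charged like ochre, but with 2.2 × 10⁻⁴ M of second catalyst. Second catalyst is what takes up open intermediate in these equations, so I scale the dose by the ratio of charges, 0.400. The dose becomes 0.597, and the same start gives 52.0%. That flask ends with open intermediate at 50.2%, more than ochre's 23.1%.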